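**Assumption:** the target is the (3R,5R,7R) isomer read from the SMILES (ring methyls cis). For the two chiral catalysts (Josiphos, IDPi) the enantiomer giving the stated configuration is used; both antipodes exist and the sense is checked on the first run.

## Retrosynthetic overview

1. Target acid ⇒ its methyl ester (saponification last). The 1,2-dioxolane is the only ring.
2. Dioxolane ⇒ acyclic C5 tertiary peroxide plus C2=C3 enoate. The O–C3 bond is closed by 5-exo oxa-Michael addition of the peroxide, the presumed biogenetic ring closure; C3 is created here.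
3. Peroxy enoate ⇒ C4–C5 disconnection, not alkene hydroperoxidation: vinylogous Mukaiyama addition of a senecioate silyl dienolate to a C5 peroxycarbenium ion from a silylperoxy methyl ketal. C5 is created here, in the same flask as the ring closure.
4. Peroxy ketal ⇒ (R)-4-methylalkan-2-one ⇒ Cu/Josiphos conjugate addition of MeMgBr to an (E)-enone (sets C7).
5. Enone ⇒ cross-metathesis of a 1-alkene with methyl vinyl ketone ⇒ hydrozirconation/Pd coupling of dec-1-en-9-yne with (E)-β-bromostyrene ⇒ 8-bromooct-1-ene plus lithium acetylide.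

## Route

Step 1
Reactants: 1 8-bromooct-1-ene; 2 lithium acetylide–ethylenediamine complex
Product: 3 dec-1-en-9-yne
Conditions: 2 (1.5 equiv), DMSO, 0 °C → rt
Reagents that add atoms: none
Why: SN2 alkylation of lithium acetylide by an unhindered primary bromide in DMSO; no stereocentre is formed.

Step 2
Reactants: 3 dec-1-en-9-yne; 4 (E)-β-bromostyrene
Product: 6 (1E,3E)-1-phenyldodeca-1,3,11-triene, via alkenylzirconocene chloride 5 (not isolated)
Conditions: Cp2Zr(H)Cl (1.05 equiv), THF, 0 °C → rt; then 4, Pd(PPh3)4 (3 mol%), THF, rt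
Reagents that add atoms: none
Why: Schwartz hydrozirconation is syn and faster at the terminal alkyne than at the terminal alkene, and the Negishi-type Pd alkenyl–alkenyl coupling retains both alkene geometries, so the E,E diene is fixed.

Step 3
Reactants: 6 (1E,3E)-1-phenyldodeca-1,3,11-triene; 7 but-3-en-2-one
Product: 8 (3E,11E,13E)-14-phenyltetradeca-3,11,13-trien-2-one
Conditions: 7 (3 equiv), Hoveyda–Grubbs II (3 mol%), CH2Cl2, 40 °C
Reagents that add atoms: none
Why: Olefin cross-metathesis of a terminal alkene with an electron-poor enone partner gives the E-enone, while the internal phenyl-conjugated diene is far less reactive towards the Ru carbene.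

Step 4
Reactants: 8 (3E,11E,13E)-14-phenyltetradeca-3,11,13-trien-2-one
Product: 10 (4R,11E,13E)-4-methyl-14-phenyltetradeca-11,13-dien-2-one, via magnesium enolate 9 (not isolated)
Conditions: MeMgBr (1.2 equiv), CuBr·SMe2 (5 mol%), Josiphos SL-J001 (6 mol%), t-BuOMe, −75 °C; then H2O
Reagents that add atoms: methylmagnesium bromide C[Mg]Br
Why: Cu(I)/Josiphos-catalysed asymmetric conjugate addition of a Grignard reagent to a linear (E)-enone delivers methyl to the Re face of C4, which sets the 4R centre (C7 of the target); the low temperature keeps 1,2-addition minor.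

Step 5
Reactants: 10 (4R,11E,13E)-4-methyl-14-phenyltetradeca-11,13-dien-2-one
Product: 12 triethyl{[(4R,11E,13E)-2-methoxy-4-methyl-14-phenyltetradeca-11,13-dien-2-yl]peroxy}silane, via hydroperoxy ketal 11 (not isolated)
Conditions: urea·H2O2 (5 equiv), Sc(OTf)3 (10 mol%), MeOH, 0 °C → rt; extractive work-up; then Et3SiCl, imidazole, DMF, 0 °C
Reagents that add atoms: urea–hydrogen peroxide NC(N)=O.OO; methanol CO; chlorotriethylsilane CC[Si](Cl)(CC)CC
Why: Lewis-acid-catalysed perhydrolysis of the ketone in methanol gives the α-methoxy hydroperoxide (hydroperoxy ketal formation) and O-silylation protects it; the new C2 centre is an irrelevant epimer mixture that is destroyed in step 7, and the diene is inert to unactivated H2O2.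

Step 6
Reactants: 13 methyl 3-methylbut-2-enoate
Product: 15 [(1-methoxy-3-methylbuta-1,3-dien-1-yl)oxy]trimethylsilane, via lithium dienolate 14 (not isolated)
Conditions: LDA (1.1 equiv), THF, −78 °C; then Me3SiCl, −78 °C → rt; distil
Reagents that add atoms: chlorotrimethylsilane C[Si](C)(C)Cl
Why: Kinetic γ-deprotonation of the senecioate and O-silylation of the dienolate is the standard preparation of this silyl dienol ether; no stereocentre is formed.

Step 7
Reactants: 12 triethyl{[(4R,11E,13E)-2-methoxy-4-methyl-14-phenyltetradeca-11,13-dien-2-yl]peroxy}silane; 15 [(1-methoxy-3-methylbuta-1,3-dien-1-yl)oxy]trimethylsilane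
Product: 18 methyl 2-[(3R,5R)-3,5-dimethyl-5-[(2R,9E,11E)-2-methyl-12-phenyldodeca-9,11-dien-1-yl]-1,2-dioxolan-3-yl]acetate, via silylperoxy enoate 16 (not isolated), via hydroperoxy enoate 17 (not isolated)
Conditions: 15 (2 equiv), chiral IDPi acid (confined BINOL-derived imidodiphosphorimidate, 2 mol%), CH2Cl2, −78 °C; then TBAF (3 equiv), THF, −78 → 0 °C; then Et2NH, CF3CH2OH, rt; preparative HPLC
Reagents that add atoms: none
Why: Proposed new method: the silylium form of the chiral acid (made in situ from 15) removes OMe from 12 to give a C5 peroxycarbenium ion paired with the chiral anion; 15 attacks through its γ-CH2 (vinylogous Mukaiyama addition) on the face giving 5R under catalyst control (C7 is too remote to help or hinder); fluoride then frees the tertiary peroxide anion, which closes the dioxolane by 5-exo oxa-Michael addition to the C2=C3 enoate as in the presumed biosynthesis; C3 forms with little selectivity (about 1:1 expected) and the 3R (cis-dimethyl) isomer is separated from its C3 epimer and any minor C5 epimer by HPLC; the closest known reaction types are Lewis-acid additions of silyl enol ethers and ketene acetals to ketone-derived peroxycarbenium ions, silylium/chiral-anion Mukaiyama and vinylogous Mukaiyama reactions that distinguish methyl from alkyl in ketone-derived oxocarbenium ions, and amine-mediated hydroperoxide-to-enoate cyclisations in CF3CH2OH.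

Step 8
Reactants: 18 methyl 2-[(3R,5R)-3,5-dimethyl-5-[(2R,9E,11E)-2-methyl-12-phenyldodeca-9,11-dien-1-yl]-1,2-dioxolan-3-yl]acetate
Product: 20 2-[(3R,5R)-3,5-dimethyl-5-[(2R,9E,11E)-2-methyl-12-phenyldodeca-9,11-dien-1-yl]-1,2-dioxolan-3-yl]acetic acid, via lithium carboxylate 19 (not isolated)
Conditions: LiOH (3 equiv), THF/H2O 3:1, 0 °C → rt; then 1 M HCl to pH 3
Reagents that add atoms: lithium hydroxide [Li+].[OH-]
Why: Saponification of the methyl ester; the fully substituted dioxolane has no hydrogen on its O-bearing carbons (no Kornblum–DeLaMare pathway), so it survives cold hydroxide and no stereocentre is touched.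

## Compound list

1 | 8-bromooct-1-ene | C=CCCCCCCBr | starting material
2 | lithium acetylide–ethylenediamine complex | [Li+].[C-]#C.NCCN | starting material
3 | dec-1-en-9-yne | C=CCCCCCCC#C | intermediate
4 | (E)-β-bromostyrene | Br/C=C/c1ccccc1 | starting material
5 | chlorobis(cyclopentadienyl)[(1E)-deca-1,9-dien-1-yl]zirconium | C=CCCCCCC/C=C/[Zr+2]Cl.c1cc[cH-]c1.c1cc[cH-]c1 | intermediate (not isolated)
6 | (1E,3E)-1-phenyldodeca-1,3,11-triene | C=CCCCCCC/C=C/C=C/c1ccccc1 | intermediate
7 | but-3-en-2-one (methyl vinyl ketone) | CC(=O)C=C | starting material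
8 | (3E,11E,13E)-14-phenyltetradeca-3,11,13-trien-2-one | CC(=O)/C=C/CCCCCC/C=C/C=C/c1ccccc1 | intermediate
9 | bromomagnesium (4R,11E,13E)-4-methyl-14-phenyltetradeca-2,11,13-trien-2-olate | C[C@H](CCCCCC/C=C/C=C/c1ccccc1)C=C(C)O[Mg]Br | intermediate (not isolated)
10 | (4R,11E,13E)-4-methyl-14-phenyltetradeca-11,13-dien-2-one | C[C@H](CCCCCC/C=C/C=C/c1ccccc1)CC(C)=O | intermediate
11 | (4R,11E,13E)-2-hydroperoxy-2-methoxy-4-methyl-14-phenyltetradeca-11,13-diene (C2 epimers) | C[C@H](CCCCCC/C=C/C=C/c1ccccc1)CC(C)(OC)OO | intermediate (not isolated)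
12 | triethyl{[(4R,11E,13E)-2-methoxy-4-methyl-14-phenyltetradeca-11,13-dien-2-yl]peroxy}silane (C2 epimers) | C[C@H](CCCCCC/C=C/C=C/c1ccccc1)CC(C)(OC)OO[Si](CC)(CC)CC | intermediate
13 | methyl 3-methylbut-2-enoate | CC(C)=CC(=O)OC | starting material
14 | lithium 1-methoxy-3-methylbuta-1,3-dien-1-olate | C=C(C)C=C(OC)O[Li] | intermediate (not isolated)
15 | [(1-methoxy-3-methylbuta-1,3-dien-1-yl)oxy]trimethylsilane | C=C(C)C=C(OC)O[Si](C)(C)C | intermediate
16 | methyl (5R,7R,14E,16E)-3,5,7-trimethyl-17-phenyl-5-[(triethylsilyl)peroxy]heptadeca-2,14,16-trienoate (2E/2Z) | C[C@H](CCCCCC/C=C/C=C/c1ccccc1)C[C@](C)(CC(C)=CC(=O)OC)OO[Si](CC)(CC)CC | intermediate (not isolated)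
17 | methyl (5R,7R,14E,16E)-5-hydroperoxy-3,5,7-trimethyl-17-phenylheptadeca-2,14,16-trienoate (2E/2Z) | C[C@H](CCCCCC/C=C/C=C/c1ccccc1)C[C@](C)(CC(C)=CC(=O)OC)OO | intermediate (not isolated)
18 | methyl 2-[(3R,5R)-3,5-dimethyl-5-[(2R,9E,11E)-2-methyl-12-phenyldodeca-9,11-dien-1-yl]-1,2-dioxolan-3-yl]acetate | C[C@H](CCCCCC/C=C/C=C/c1ccccc1)C[C@]1(C)C[C@](C)(CC(=O)OC)OO1 | intermediate
19 | lithium 2-[(3R,5R)-3,5-dimethyl-5-[(2R,9E,11E)-2-methyl-12-phenyldodeca-9,11-dien-1-yl]-1,2-dioxolan-3-yl]acetate | C[C@H](CCCCCC/C=C/C=C/c1ccccc1)C[C@]1(C)C[C@](C)(CC(=O)[O-])OO1.[Li+] | intermediate (not isolated)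
20 | 2-[(3R,5R)-3,5-dimethyl-5-[(2R,9E,11E)-2-methyl-12-phenyldodeca-9,11-dien-1-yl]-1,2-dioxolan-3-yl]acetic acid | C[C@H](CCCCCC/C=C/C=C/c1ccccc1)C[C@]1(C)C[C@](C)(CC(=O)O)OO1 | target

## Step count and risks

Total steps: 8. Longest linear sequence: 7 (steps 1–5, 7, 8; step 6 is a one-step side branch).

**Step 7 (most likely to fail).** The risks are:
- ionisation of 12 may expel the silylperoxy group instead of OMe, or trigger a Criegee-type rearrangement;
- α- rather than γ-attack of the dienolate;
- facial control at C5 by the chiral anion is unproven; without it the 5-epimer forms about 1:1 and must also be removed by HPLC;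
- the oxa-Michael addition to a β,β-disubstituted enoate may be slow or divert to an epoxide by enolate attack on the O–O bond.

Fallback: starting from 12, the same peroxycarbenium ion is generated with TMSOTf and trapped with the simpler, strongly nucleophilic 2-(trimethylsiloxy)propene. This gives the β-silylperoxy ketone (4R,6R,13E,15E)-4,6-dimethyl-16-phenyl-4-[(triethylsilyl)peroxy]hexadeca-13,15-dien-2-one F1. TBAF frees the hydroperoxide, which closes onto the ketone to the peroxyhemiketal (5R)-3,5-dimethyl-5-[(2R,9E,11E)-2-methyl-12-phenyldodeca-9,11-dien-1-yl]-1,2-dioxolan-3-ol F2. MeOH/PPTS converts this into (5R)-3-methoxy-3,5-dimethyl-5-[(2R,9E,11E)-2-methyl-12-phenyldodeca-9,11-dien-1-yl]-1,2-dioxolane F3. TiCl4 with 1-(tert-butyldimethylsilyloxy)-1-methoxyethene then replaces OMe by CH2CO2Me through the cyclic peroxycarbenium ion, and the route is rejoined at 18. In this fallback the ring is closed by peroxyhemiketalisation and C3 is made by C–C bond formation; C3 epimers are again separated.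

**Step 5.** The hydroperoxy ketal 11 sits in equilibrium with ketone, dimethyl ketal and gem-dihydroperoxide, and 11 and 12 are acid- and silica-sensitive.

Fallback: starting from 10, ethereal H2O2 with catalytic phosphomolybdic acid drives the ketone fully to the gem-dihydroperoxide (4R,11E,13E)-2,2-dihydroperoxy-4-methyl-14-phenyltetradeca-11,13-diene F4. Et3SiCl/imidazole gives (4R,11E,13E)-4-methyl-14-phenyl-2,2-bis[(triethylsilyl)peroxy]tetradeca-11,13-diene F5. Under the step 7 conditions F5 ionises by loss of one silylperoxy group to the same C5 peroxycarbenium ion, and the route is rejoined at 16.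

**Step 4.** MeMgBr is the least reactive Grignard reagent in this enone addition; competing 1,2-addition or an ee below about 95% would leave C7 epimers in every later intermediate.

Fallback: starting from 6, cross-metathesis with S-ethyl thioacrylate (Hoveyda–Grubbs II) gives S-ethyl (2E,10E,12E)-13-phenyltrideca-2,10,12-trienethioate F6. MeMgBr with CuBr·SMe2/Josiphos at −75 °C, on the substrate class where this methyl addition is most reliable and free of 1,2-addition, gives S-ethyl (3R,10E,12E)-3-methyl-13-phenyltrideca-10,12-dienethioate F7. Me2CuLi (Et2O, −78 °C) converts the thioester into the methyl ketone, and the route is rejoined at 10.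

## Further compounds

F1 | step 7 | (4R,6R,13E,15E)-4,6-dimethyl-16-phenyl-4-[(triethylsilyl)peroxy]hexadeca-13,15-dien-2-one | C[C@H](CCCCCC/C=C/C=C/c1ccccc1)C[C@](C)(CC(C)=O)OO[Si](CC)(CC)CC
F2 | step 7 | (5R)-3,5-dimethyl-5-[(2R,9E,11E)-2-methyl-12-phenyldodeca-9,11-dien-1-yl]-1,2-dioxolan-3-ol | C[C@H](CCCCCC/C=C/C=C/c1ccccc1)C[C@]1(C)CC(C)(O)OO1
F3 | step 7 | (5R)-3-methoxy-3,5-dimethyl-5-[(2R,9E,11E)-2-methyl-12-phenyldodeca-9,11-dien-1-yl]-1,2-dioxolane | C[C@H](CCCCCC/C=C/C=C/c1ccccc1)C[C@]1(C)CC(C)(OC)OO1
F4 | step 5 | (4R,11E,13E)-2,2-dihydroperoxy-4-methyl-14-phenyltetradeca-11,13-diene | C[C@H](CCCCCC/C=C/C=C/c1ccccc1)CC(C)(OO)OO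
F5 | step 5 | (4R,11E,13E)-4-methyl-14-phenyl-2,2-bis[(triethylsilyl)peroxy]tetradeca-11,13-diene | C[C@H](CCCCCC/C=C/C=C/c1ccccc1)CC(C)(OO[Si](CC)(CC)CC)OO[Si](CC)(CC)CC
F6 | step 4 | S-ethyl (2E,10E,12E)-13-phenyltrideca-2,10,12-trienethioate | CCSC(=O)/C=C/CCCCCC/C=C/C=C/c1ccccc1
F7 | step 4 | S-ethyl (3R,10E,12E)-3-methyl-13-phenyltrideca-10,12-dienethioate | C[C@H](CCCCCC/C=C/C=C/c1ccccc1)CC(=O)SCC
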